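**Retrosynthetic overview**

1. The target comes from its tridecabenzyl ether by one global hydrogenolysis.
2. The tridecabenzyl ether is made in one acid-mediated operation that forms three aryl C–C bonds: C4′–C4a′ (lower pyran, 6-endo epoxy-arene closure), C4–C4a (upper pyran, acetal/oxocarbenium closure) and C4–C8′ (interflavan bond, 4β, trans to the participating 3-O-galloyl group).
3. Both cyclisation substrates are 3,5-dibenzyloxyphenyl ethers of one erythro diol. Epoxide closure with retention gives the 2,3-trans lower precursor; primary oxidation/acetalisation followed by Mitsunobu galloylation with inversion gives the 2,3-cis upper precursor.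
4. The diol comes from benzylic phenoxide opening (inversion) of a single Sharpless epoxy alcohol, which supplies C2 and C3 of both flavan units; the O1–C2 bonds are therefore made before either pyran ring exists.
5. Ring order: oxirane (step 3), terminal oxirane (step 5), then lower pyran and upper pyran in the same flask (step 8); all benzene rings are bought.

Assumption: benzyl is the only protecting group, and the three benzyl-protected aromatic building blocks are taken as catalogue items (each is one or two routine steps from gallic acid or phloroglucinol).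

**Route**

Step 1
Reactants: 1 3,4,5-tris(benzyloxy)benzaldehyde
Product: 2 ethyl (E)-3-[3,4,5-tris(benzyloxy)phenyl]prop-2-enoate
Conditions: (EtO)2P(O)CH2CO2Et, NaH, THF, 0 °C → rt
Reagents that add atoms: triethyl phosphonoacetate CCOC(=O)CP(=O)(OCC)OCC
Why: Horner–Wadsworth–Emmons olefination of an aromatic aldehyde with a stabilised phosphonate anion gives the (E)-enoate selectively (no stereocentre).

Step 2
Reactants: 2 ethyl (E)-3-[3,4,5-tris(benzyloxy)phenyl]prop-2-enoate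
Product: 3 (E)-3-[3,4,5-tris(benzyloxy)phenyl]prop-2-en-1-ol
Conditions: DIBAL-H (2.5 equiv), CH2Cl2, −78 → 0 °C; Rochelle salt work-up
Reagents that add atoms: none
Why: DIBAL-H 1,2-reduction of the enoate stops at the allylic alcohol needed for titanium-directed epoxidation.

Step 3
Reactants: 3 (E)-3-[3,4,5-tris(benzyloxy)phenyl]prop-2-en-1-ol
Product: 4 [(2S,3S)-3-[3,4,5-tris(benzyloxy)phenyl]oxiran-2-yl]methanol
Conditions: Ti(OiPr)4 (10 mol%), L-(+)-DET (12 mol%), t-BuOOH (2 equiv), 4 Å MS, CH2Cl2, −20 °C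
Reagents that add atoms: tert-butyl hydroperoxide CC(C)(C)OO
Why: Katsuki–Sharpless asymmetric epoxidation with L-(+)-DET gives the (2S,3S)-epoxy alcohol from an (E)-cinnamyl alcohol, fixing the two carbons that become C2 and C3 of both flavan units.

Step 4
Reactants: 4 [(2S,3S)-3-[3,4,5-tris(benzyloxy)phenyl]oxiran-2-yl]methanol; 5 3,5-bis(benzyloxy)phenol
Product: 6 (2S,3R)-3-[3,5-bis(benzyloxy)phenoxy]-3-[3,4,5-tris(benzyloxy)phenyl]propane-1,2-diol
Conditions: 5 (1.5 equiv), NaOH (1.5 equiv), dioxane/H2O 3:1, 70 °C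
Reagents that add atoms: none
Why: Base-mediated SN2 opening of a trans-3-arylglycidol by a phenoxide at the benzylic carbon with inversion (the reboxetine-type aryloxy-diol synthesis) gives the erythro aryl ether; its (R) benzylic centre is C2 of both units and its ArO–C bond becomes O1–C2.

Step 5
Reactants: 6 (2S,3R)-3-[3,5-bis(benzyloxy)phenoxy]-3-[3,4,5-tris(benzyloxy)phenyl]propane-1,2-diol
Product: 8 (2S)-2-{(R)-[3,5-bis(benzyloxy)phenoxy][3,4,5-tris(benzyloxy)phenyl]methyl}oxirane, via primary tosylate 7 (not isolated)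
Conditions: TsCl (1.05 equiv), Bu2SnO (2 mol%), Et3N, CH2Cl2, 0 °C → rt; then K2CO3, MeOH, rt
Reagents that add atoms: none
Why: Tin-catalysed selective tosylation of the primary hydroxyl and intramolecular Williamson closure give the terminal epoxide without breaking the secondary C–O bond, so the (S) carbinol centre (future C3 of the lower unit) is retained.

Step 6
Reactants: 6 (2S,3R)-3-[3,5-bis(benzyloxy)phenoxy]-3-[3,4,5-tris(benzyloxy)phenyl]propane-1,2-diol
Product: 10 (1R,2R)-1-[3,5-bis(benzyloxy)phenoxy]-3,3-dimethoxy-1-[3,4,5-tris(benzyloxy)phenyl]propan-2-ol, via hydroxy aldehyde 9 (not isolated)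
Conditions: TEMPO (0.1 equiv), PhI(OAc)2 (1.1 equiv), CH2Cl2, 0 °C → rt; then HC(OMe)3, MeOH, CSA (cat.), rt
Reagents that add atoms: trimethyl orthoformate COC(OC)OC
Why: TEMPO/PhI(OAc)2 oxidation is selective for the primary alcohol, and the labile α-hydroxy aldehyde is trapped at once as its dimethyl acetal by acid-catalysed acetalisation; no bond at a stereocentre is broken (the descriptor changes only through CIP priorities).

Step 7
Reactants: 10 (1R,2R)-1-[3,5-bis(benzyloxy)phenoxy]-3,3-dimethoxy-1-[3,4,5-tris(benzyloxy)phenyl]propan-2-ol; 11 3,4,5-tris(benzyloxy)benzoic acid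
Product: 12 (1R,2S)-1-[3,5-bis(benzyloxy)phenoxy]-3,3-dimethoxy-1-[3,4,5-tris(benzyloxy)phenyl]propan-2-yl 3,4,5-tris(benzyloxy)benzoate
Conditions: PPh3, DIAD, toluene, 0 °C → rt
Reagents that add atoms: none
Why: Mitsunobu esterification of the secondary alcohol proceeds by SN2 inversion, which installs the gallate and converts the erythro into the threo (future 2,3-cis) arrangement in one step.

Step 8
Reactants: 12 (1R,2S)-1-[3,5-bis(benzyloxy)phenoxy]-3,3-dimethoxy-1-[3,4,5-tris(benzyloxy)phenyl]propan-2-yl 3,4,5-tris(benzyloxy)benzoate; 8 (2S)-2-{(R)-[3,5-bis(benzyloxy)phenoxy][3,4,5-tris(benzyloxy)phenyl]methyl}oxirane (2.5 equiv)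
Product: 15 5,7,3′,4′,5′-penta-O-benzyl-3-O-[3,4,5-tris(benzyloxy)benzoyl]-(−)-epigallocatechin-(4β→8)-5,7,3′,4′,5′-penta-O-benzyl-(+)-gallocatechin, via pentabenzyl gallocatechin 13 (not isolated), via 4-methoxyflavan gallate 14 (not isolated)
Conditions: 8, TMSOTf (0.3 equiv), 4 Å MS, CH2Cl2, −78 °C, 20 min; then 12 added over 1 h, −78 → −30 °C; Et3N quench, aq. NaHCO3, citric acid/MeOH wash
Reagents that add atoms: none
Why: Proposed new method: the acid first isomerises epoxide 8 by 6-endo epoxy-arene Friedel–Crafts closure at the terminal carbon (C4′–C4a′, C2′/C3′ untouched, giving 2,3-trans 13), then ionises the acetal of 12 to an oxocarbenium ion that is captured by the ortho carbon of its own 3,5-dibenzyloxyphenyl ether (intramolecular Friedel–Crafts hydroxyalkylation, C4–C4a, C2/C3 untouched, giving 2,3-cis 14), whose benzylic 4-OMe ionises again to a C4 cation bridged on the α face by the 3-O-galloyl carbonyl so that C8 of 13 adds from the β face (3,4-trans, 4β; C8 over C6 as in couplings of benzyl-protected flavan-3-ols); the closest known reactions are the Lewis-acid cyclisation of aryl glycidyl ethers to chroman-3-ols, the cyclisation of 3-aryloxypropanal acetals to 4-alkoxychromans and the TMSOTf-mediated coupling of 4-alkoxyflavan-3-ol esters with flavan-3-ols.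

Step 9
Reactants: 15 5,7,3′,4′,5′-penta-O-benzyl-3-O-[3,4,5-tris(benzyloxy)benzoyl]-(−)-epigallocatechin-(4β→8)-5,7,3′,4′,5′-penta-O-benzyl-(+)-gallocatechin
Product: 16 (−)-epigallocatechin 3-O-gallate-(4β→8)-(+)-gallocatechin (target)
Conditions: H2 (1 atm), 20% Pd(OH)2/C, THF/MeOH/H2O, rt; Sephadex LH-20
Reagents that add atoms: none
Why: Hydrogenolysis of all thirteen benzyl ethers over Pearlman's catalyst under neutral conditions leaves the gallate ester, the interflavan C–C bond and the five stereocentres untouched (the usual last step of procyanidin gallate syntheses).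

**Compound list**

1 | 3,4,5-tris(benzyloxy)benzaldehyde | O=Cc1cc(OCc2ccccc2)c(OCc2ccccc2)c(OCc2ccccc2)c1 | starting material
2 | ethyl (E)-3-[3,4,5-tris(benzyloxy)phenyl]prop-2-enoate | CCOC(=O)/C=C/c1cc(OCc2ccccc2)c(OCc2ccccc2)c(OCc2ccccc2)c1 | intermediate
3 | (E)-3-[3,4,5-tris(benzyloxy)phenyl]prop-2-en-1-ol | OC/C=C/c1cc(OCc2ccccc2)c(OCc2ccccc2)c(OCc2ccccc2)c1 | intermediate
4 | [(2S,3S)-3-[3,4,5-tris(benzyloxy)phenyl]oxiran-2-yl]methanol | OC[C@@H]1O[C@H]1c1cc(OCc2ccccc2)c(OCc2ccccc2)c(OCc2ccccc2)c1 | intermediate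
5 | 3,5-bis(benzyloxy)phenol | Oc1cc(OCc2ccccc2)cc(OCc2ccccc2)c1 | starting material
6 | (2S,3R)-3-[3,5-bis(benzyloxy)phenoxy]-3-[3,4,5-tris(benzyloxy)phenyl]propane-1,2-diol | OC[C@H](O)[C@H](Oc1cc(OCc2ccccc2)cc(OCc2ccccc2)c1)c1cc(OCc2ccccc2)c(OCc2ccccc2)c(OCc2ccccc2)c1 | intermediate
7 | (2S,3R)-3-[3,5-bis(benzyloxy)phenoxy]-2-hydroxy-3-[3,4,5-tris(benzyloxy)phenyl]propyl 4-methylbenzenesulfonate | Cc1ccc(cc1)S(=O)(=O)OC[C@H](O)[C@H](Oc1cc(OCc2ccccc2)cc(OCc2ccccc2)c1)c1cc(OCc2ccccc2)c(OCc2ccccc2)c(OCc2ccccc2)c1 | intermediate (not isolated)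
8 | (2S)-2-{(R)-[3,5-bis(benzyloxy)phenoxy][3,4,5-tris(benzyloxy)phenyl]methyl}oxirane | C1O[C@@H]1[C@H](Oc1cc(OCc2ccccc2)cc(OCc2ccccc2)c1)c1cc(OCc2ccccc2)c(OCc2ccccc2)c(OCc2ccccc2)c1 | intermediate
9 | (2R,3R)-3-[3,5-bis(benzyloxy)phenoxy]-2-hydroxy-3-[3,4,5-tris(benzyloxy)phenyl]propanal | O=C[C@H](O)[C@H](Oc1cc(OCc2ccccc2)cc(OCc2ccccc2)c1)c1cc(OCc2ccccc2)c(OCc2ccccc2)c(OCc2ccccc2)c1 | intermediate (not isolated)
10 | (1R,2R)-1-[3,5-bis(benzyloxy)phenoxy]-3,3-dimethoxy-1-[3,4,5-tris(benzyloxy)phenyl]propan-2-ol | COC(OC)[C@H](O)[C@H](Oc1cc(OCc2ccccc2)cc(OCc2ccccc2)c1)c1cc(OCc2ccccc2)c(OCc2ccccc2)c(OCc2ccccc2)c1 | intermediate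
11 | 3,4,5-tris(benzyloxy)benzoic acid | OC(=O)c1cc(OCc2ccccc2)c(OCc2ccccc2)c(OCc2ccccc2)c1 | starting material
12 | (1R,2S)-1-[3,5-bis(benzyloxy)phenoxy]-3,3-dimethoxy-1-[3,4,5-tris(benzyloxy)phenyl]propan-2-yl 3,4,5-tris(benzyloxy)benzoate | COC(OC)[C@@H](OC(=O)c1cc(OCc2ccccc2)c(OCc2ccccc2)c(OCc2ccccc2)c1)[C@H](Oc1cc(OCc2ccccc2)cc(OCc2ccccc2)c1)c1cc(OCc2ccccc2)c(OCc2ccccc2)c(OCc2ccccc2)c1 | intermediate
13 | (2R,3S)-5,7-bis(benzyloxy)-2-[3,4,5-tris(benzyloxy)phenyl]chroman-3-ol (penta-O-benzyl-(+)-gallocatechin) | O[C@H]1Cc2c(OCc3ccccc3)cc(OCc3ccccc3)cc2O[C@@H]1c1cc(OCc2ccccc2)c(OCc2ccccc2)c(OCc2ccccc2)c1 | intermediate (not isolated)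
14 | (2R,3R)-5,7-bis(benzyloxy)-4-methoxy-2-[3,4,5-tris(benzyloxy)phenyl]chroman-3-yl 3,4,5-tris(benzyloxy)benzoate (2,3-cis; C4 epimer mixture, C4 left undefined) | O=C(O[C@@H]1C(OC)c2c(OCc3ccccc3)cc(OCc3ccccc3)cc2O[C@@H]1c1cc(OCc2ccccc2)c(OCc2ccccc2)c(OCc2ccccc2)c1)c1cc(OCc2ccccc2)c(OCc2ccccc2)c(OCc2ccccc2)c1 | intermediate (not isolated)
15 | 5,7,3′,4′,5′-penta-O-benzyl-3-O-[3,4,5-tris(benzyloxy)benzoyl]-(−)-epigallocatechin-(4β→8)-5,7,3′,4′,5′-penta-O-benzyl-(+)-gallocatechin | O=C(O[C@@H]1[C@@H](c2c(OCc4ccccc4)cc(OCc4ccccc4)c3c2O[C@H](c2cc(OCc4ccccc4)c(OCc4ccccc4)c(OCc4ccccc4)c2)[C@@H](O)C3)c2c(OCc3ccccc3)cc(OCc3ccccc3)cc2O[C@@H]1c1cc(OCc2ccccc2)c(OCc2ccccc2)c(OCc2ccccc2)c1)c1cc(OCc2ccccc2)c(OCc2ccccc2)c(OCc2ccccc2)c1 | intermediate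
16 | (−)-epigallocatechin 3-O-gallate-(4β→8)-(+)-gallocatechin (upper unit 2R,3R with 4β aryl; lower unit 2R,3S) | O=C(O[C@@H]1[C@@H](c2c(O)cc(O)c3c2O[C@H](c2cc(O)c(O)c(O)c2)[C@@H](O)C3)c2c(O)cc(O)cc2O[C@@H]1c1cc(O)c(O)c(O)c1)c1cc(O)c(O)c(O)c1 | target

**Step count and risks**

Total step count: 9. Longest linear sequence: 8 steps (steps 1, 2, 3, 4, 6, 7, 8, 9, from 1 to 16); the lower-unit branch is step 5.

Steps most likely to fail:

Step 8 (most risk). Three Friedel–Crafts events must occur in order in one flask. Possible failures are 5-exo instead of 6-endo opening of epoxide 8, self-condensation of the upper cation, C6 instead of C8 attack, and ionisation of the benzylic aryl ethers. The fallback sets out from 12 and 8 and returns at 15, and separates the three events. Epoxide 8 alone is cyclised with BF3·OEt2 in CH2Cl2 at −78 °C and pentabenzyl gallocatechin 13 is isolated. Acetal 12 is cyclised with BF3·OEt2 in the presence of 1.05 equiv of benzyl mercaptan, so that the oxocarbenium/thionium ion closes onto the aryl ether and the flavan-4-yl cation is trapped as the bench-stable 4β-(benzylsulfanyl)flavan gallate F1. F1 is then activated thiophilically with AgBF4 in THF/CH2Cl2 at 0 °C in the presence of 3 equiv of 13, giving 15 by the established 4-thioether coupling.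

Step 6. PhI(OAc)2 can cleave the 1,2-diol, and the α-hydroxy aldehyde 9 can epimerise or undergo a ketol shift before it is acetalised. The fallback sets out from 6 and returns at 12 (it replaces steps 6 and 7); inversion is done before oxidation. The primary hydroxyl of 6 is silylated (TBSCl, imidazole) to the primary silyl ether F2. Mitsunobu reaction of F2 with 11 (PPh3, DIAD) gives the inverted gallate silyl ether F3. HF·pyridine removes the silyl group to give the primary alcohol F4. Dess–Martin oxidation gives the α-galloyloxy aldehyde F5, which is acetalised (HC(OMe)3, MeOH, CSA) to 12.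

Step 7. The carbinol is hindered and flanked by an acetal, and the benzoic acid is only weakly acidic, so the Mitsunobu reaction may be slow or give elimination. The fallback sets out from 10 and returns at 12, and replaces the redox condensation by sulfonate displacement. Alcohol 10 is converted with Tf2O/pyridine at −30 °C into the triflate F6, which is displaced with inversion by caesium 3,4,5-tris(benzyloxy)benzoate (from 11 and Cs2CO3, 18-crown-6, toluene), as in Lattrell–Dax inversions next to an acetal carbon in sugars.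

Further compounds
F1 | step 8 | 4β-(benzylsulfanyl)-5,7,3′,4′,5′-penta-O-benzyl-(−)-epigallocatechin 3-O-[3,4,5-tris(benzyloxy)benzoate] | O=C(O[C@@H]1[C@@H](SCc2ccccc2)c2c(OCc3ccccc3)cc(OCc3ccccc3)cc2O[C@@H]1c1cc(OCc2ccccc2)c(OCc2ccccc2)c(OCc2ccccc2)c1)c1cc(OCc2ccccc2)c(OCc2ccccc2)c(OCc2ccccc2)c1
F2 | step 6 | (1R,2S)-1-[3,5-bis(benzyloxy)phenoxy]-3-[(tert-butyldimethylsilyl)oxy]-1-[3,4,5-tris(benzyloxy)phenyl]propan-2-ol | CC(C)(C)[Si](C)(C)OC[C@H](O)[C@H](Oc1cc(OCc2ccccc2)cc(OCc2ccccc2)c1)c1cc(OCc2ccccc2)c(OCc2ccccc2)c(OCc2ccccc2)c1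
F3 | step 6 | (1R,2R)-1-[3,5-bis(benzyloxy)phenoxy]-3-[(tert-butyldimethylsilyl)oxy]-1-[3,4,5-tris(benzyloxy)phenyl]propan-2-yl 3,4,5-tris(benzyloxy)benzoate | CC(C)(C)[Si](C)(C)OC[C@@H](OC(=O)c1cc(OCc2ccccc2)c(OCc2ccccc2)c(OCc2ccccc2)c1)[C@H](Oc1cc(OCc2ccccc2)cc(OCc2ccccc2)c1)c1cc(OCc2ccccc2)c(OCc2ccccc2)c(OCc2ccccc2)c1
F4 | step 6 | (1R,2R)-1-[3,5-bis(benzyloxy)phenoxy]-3-hydroxy-1-[3,4,5-tris(benzyloxy)phenyl]propan-2-yl 3,4,5-tris(benzyloxy)benzoate | OC[C@@H](OC(=O)c1cc(OCc2ccccc2)c(OCc2ccccc2)c(OCc2ccccc2)c1)[C@H](Oc1cc(OCc2ccccc2)cc(OCc2ccccc2)c1)c1cc(OCc2ccccc2)c(OCc2ccccc2)c(OCc2ccccc2)c1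
F5 | step 6 | (1R,2S)-1-[3,5-bis(benzyloxy)phenoxy]-3-oxo-1-[3,4,5-tris(benzyloxy)phenyl]propan-2-yl 3,4,5-tris(benzyloxy)benzoate | O=C[C@@H](OC(=O)c1cc(OCc2ccccc2)c(OCc2ccccc2)c(OCc2ccccc2)c1)[C@H](Oc1cc(OCc2ccccc2)cc(OCc2ccccc2)c1)c1cc(OCc2ccccc2)c(OCc2ccccc2)c(OCc2ccccc2)c1
F6 | step 7 | (1R,2R)-1-[3,5-bis(benzyloxy)phenoxy]-3,3-dimethoxy-1-[3,4,5-tris(benzyloxy)phenyl]propan-2-yl trifluoromethanesulfonate | COC(OC)[C@H](OS(=O)(=O)C(F)(F)F)[C@H](Oc1cc(OCc2ccccc2)cc(OCc2ccccc2)c1)c1cc(OCc2ccccc2)c(OCc2ccccc2)c(OCc2ccccc2)c1
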